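**Retrosynthetic overview**

1. Last disconnection: the four arm phenols are carried as benzyl ethers and the C5 hydroxyl as a methyl ether; one BCl3 operation at the end removes all five and leaves the C7 methoxy group.
2. Key disconnection: the C4–C4a bond (closure of pyranone ring C by Friedel–Crafts cycloacylation of an (S)-3-aryloxy-3-phenylpropanoic acid) together with the C6–CH2 and C8–CH2 bonds, all three made in one flask from that acid and two equivalents of one benzylic alcohol (the arm).
3. Enabling feature: ring A is a phloroglucinol nucleus whose C6 and C8 carry the same arm. In the 3,5-dimethoxyphenyl ether the two carbons ortho to the ether oxygen are equivalent, so closure at either gives the same C4a. Once C4 is attached, C6 and C8 are the only unsubstituted ring A carbons (each between two oxygens, meta to C4=O), so exhaustive benzylation needs no regiocontrol.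
4. C2 (S): the O1–C2 bond comes from Mitsunobu inversion of ethyl (R)-3-hydroxy-3-phenylpropanoate with 3,5-dimethoxyphenol. The arm comes from a Suzuki–Miyaura benzyl–aryl coupling followed by aldehyde reduction.
5. Ring order: rings A and B and the four arm rings are bought; ring C is the only ring made, in the key step.

Key step: step 5

Assumption: the stereodescriptor of the target SMILES is read as (2S); 2-(benzyloxy)benzyl bromide, [4-(benzyloxy)-3-formylphenyl]boronic acid and ethyl (R)-3-hydroxy-3-phenylpropanoate are taken as catalogue compounds.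

**Route**

Step 1
Reactants: 1 2-(benzyloxy)benzyl bromide; 2 [4-(benzyloxy)-3-formylphenyl]boronic acid
Product: 3 2-(benzyloxy)-5-[2-(benzyloxy)benzyl]benzaldehyde
Conditions: Pd(PPh3)4 (3 mol%), K2CO3, 1,2-dimethoxyethane/H2O, 80 °C
Reagents that add atoms: none
Why: Suzuki–Miyaura coupling of a benzylic bromide with an arylboronic acid is a standard route to diarylmethanes, tolerates the aldehyde, and the bought boronic acid fixes the arm pattern (CH2 para and CHO ortho to the benzyloxy group).

Step 2
Reactants: 3 2-(benzyloxy)-5-[2-(benzyloxy)benzyl]benzaldehyde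
Product: 4 {2-(benzyloxy)-5-[2-(benzyloxy)benzyl]phenyl}methanol
Conditions: NaBH4, MeOH/THF, 0 °C
Reagents that add atoms: none
Why: Hydride reduction of an aromatic aldehyde to the benzylic alcohol should be clean and leaves the benzyl ethers and the diarylmethane untouched.

Step 3
Reactants: 5 3,5-dimethoxyphenol; 6 ethyl (R)-3-hydroxy-3-phenylpropanoate
Product: 7 ethyl (S)-3-(3,5-dimethoxyphenoxy)-3-phenylpropanoate
Conditions: PPh3, DIAD (slow addition), toluene, 0 °C to rt
Reagents that add atoms: none
Why: In this Mitsunobu etherification the phenoxide displaces the benzylic alkoxyphosphonium ion by SN2 with inversion, so the (R)-alcohol should give the (S)-aryl ether and thereby set C2 of the target.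

Step 4
Reactants: 7 ethyl (S)-3-(3,5-dimethoxyphenoxy)-3-phenylpropanoate
Product: 8 (S)-3-(3,5-dimethoxyphenoxy)-3-phenylpropanoic acid
Conditions: LiOH, THF/H2O, 0 °C; then 1 M HCl to pH 3
Reagents that add atoms: lithium hydroxide, [Li+].[OH-]
Why: Saponification at 0 °C attacks the ester carbonyl faster than the α-position is deprotonated, so loss of phenoxide by E1cB should stay minor and the stereocenter, which is not acidic, is untouched.

Step 5
Reactants: 8 (S)-3-(3,5-dimethoxyphenoxy)-3-phenylpropanoic acid; 4 {2-(benzyloxy)-5-[2-(benzyloxy)benzyl]phenyl}methanol (2.3 equiv)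
Product: 13 (2S)-6,8-bis{2-(benzyloxy)-5-[2-(benzyloxy)benzyl]benzyl}-5,7-dimethoxy-2-phenylchroman-4-one, via mixed trifluoroacetic anhydride 9 (not isolated), via (S)-5,7-dimethoxyflavanone 10 (not isolated), via 6-monobenzylated flavanone 11 (not isolated), via 8-monobenzylated flavanone 12 (not isolated)
Conditions: trifluoroacetic anhydride (TFAA, 1.05 equiv), CH2Cl2 (0.05 M), 0 °C to rt; then 1,1,1,3,3,3-hexafluoropropan-2-ol (HFIP), 4 (2.3 equiv, slow addition), rt to 40 °C, same flask
Reagents that add atoms: none
Why: TFAA turns acid 8 into acyl trifluoroacetate 9, whose carbonyl carbon (C4) is attacked by the ring carbon ortho to the ether oxygen (C4a) of the 1,3,5-trioxygenated ring, closing ring C in a 6-exo-trig Friedel–Crafts cycloacylation to give 10; the trifluoroacetic acid released, in HFIP, then ionizes two molecules of alcohol 4 to ortho-alkoxy-stabilized benzyl cations that alkylate C6 and C8 through 11 and 12. The closest known reaction types are the TFAA-mediated cyclization of 3-aryloxypropanoic acids to chroman-4-ones and the acid/HFIP-promoted dehydrative Friedel–Crafts benzylation of polyalkoxyarenes, including the C-benzylation of flavanone A rings. No stereocenter is created; C2 is not part of any bond made or broken, and without base the flavanone should not open to the chalcone, so the (S) configuration is expected to be retained. Ring closure needs no regiocontrol because the two ortho carbons of the 3,5-dimethoxyphenyl ether are equivalent and the para carbon cannot be reached by the tether. Benzylation needs no regiocontrol either, because acylation comes first and leaves C6 and C8 as the only free ring A positions, which are both to be filled. Chemoselectivity rests on ring A being the most nucleophilic arene present (each reacting carbon is ortho or para to three oxygens and only meta to the carbonyl), on slow addition of 4 to keep the cation scarce, and on aryl benzyl ethers being stable to trifluoroacetic acid/HFIP at or below 40 °C.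

Step 6
Reactants: 13 (2S)-6,8-bis{2-(benzyloxy)-5-[2-(benzyloxy)benzyl]benzyl}-5,7-dimethoxy-2-phenylchroman-4-one
Product: 14 5''-(2''''-hydroxybenzyl)uvarinol, (2S)-5-hydroxy-6,8-bis[2-hydroxy-5-(2-hydroxybenzyl)benzyl]-7-methoxy-2-phenylchroman-4-one
Conditions: BCl3, pentamethylbenzene, CH2Cl2, −78 °C to 0 °C; then MeOH, aqueous work-up
Reagents that add atoms: none
Why: BCl3 with pentamethylbenzene as a non-basic benzyl-cation trap is a known low-temperature cleavage of aryl benzyl ethers, and on warming BCl3 should demethylate only the C5 methoxy group, the one that can form a six-membered boron chelate with the C4 carbonyl, leaving the C7 methyl ether, the ketone and C2 intact.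

**Compound list**

1 | 2-(benzyloxy)benzyl bromide | BrCc1ccccc1OCc1ccccc1 | starting material
2 | [4-(benzyloxy)-3-formylphenyl]boronic acid | OB(O)c1ccc(OCc2ccccc2)c(C=O)c1 | starting material
3 | 2-(benzyloxy)-5-[2-(benzyloxy)benzyl]benzaldehyde | O=Cc1cc(Cc2ccccc2OCc2ccccc2)ccc1OCc1ccccc1 | intermediate
4 | {2-(benzyloxy)-5-[2-(benzyloxy)benzyl]phenyl}methanol | OCc1cc(Cc2ccccc2OCc2ccccc2)ccc1OCc1ccccc1 | intermediate
5 | 3,5-dimethoxyphenol | COc1cc(O)cc(OC)c1 | starting material
6 | ethyl (R)-3-hydroxy-3-phenylpropanoate | CCOC(=O)C[C@@H](O)c1ccccc1 | starting material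
7 | ethyl (S)-3-(3,5-dimethoxyphenoxy)-3-phenylpropanoate | CCOC(=O)C[C@H](Oc1cc(OC)cc(OC)c1)c1ccccc1 | intermediate
8 | (S)-3-(3,5-dimethoxyphenoxy)-3-phenylpropanoic acid | OC(=O)C[C@H](Oc1cc(OC)cc(OC)c1)c1ccccc1 | intermediate
9 | (S)-3-(3,5-dimethoxyphenoxy)-3-phenylpropanoic trifluoroacetic anhydride (not isolated) | O=C(C[C@H](Oc1cc(OC)cc(OC)c1)c1ccccc1)OC(=O)C(F)(F)F | intermediate
10 | (S)-5,7-dimethoxyflavanone, (2S)-5,7-dimethoxy-2-phenylchroman-4-one (not isolated) | COc1cc(OC)c2c(c1)O[C@H](c1ccccc1)CC2=O | intermediate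
11 | (2S)-6-{2-(benzyloxy)-5-[2-(benzyloxy)benzyl]benzyl}-5,7-dimethoxy-2-phenylchroman-4-one (not isolated) | COc1c(Cc2cc(Cc3ccccc3OCc3ccccc3)ccc2OCc2ccccc2)c(OC)c2c(c1)O[C@H](c1ccccc1)CC2=O | intermediate
12 | (2S)-8-{2-(benzyloxy)-5-[2-(benzyloxy)benzyl]benzyl}-5,7-dimethoxy-2-phenylchroman-4-one (not isolated) | COc1cc(OC)c2c(c1Cc1cc(Cc3ccccc3OCc3ccccc3)ccc1OCc1ccccc1)O[C@H](c1ccccc1)CC2=O | intermediate
13 | (2S)-6,8-bis{2-(benzyloxy)-5-[2-(benzyloxy)benzyl]benzyl}-5,7-dimethoxy-2-phenylchroman-4-one | COc1c(Cc2cc(Cc3ccccc3OCc3ccccc3)ccc2OCc2ccccc2)c(OC)c2c(c1Cc1cc(Cc3ccccc3OCc3ccccc3)ccc1OCc1ccccc1)O[C@H](c1ccccc1)CC2=O | intermediate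
14 | 5''-(2''''-hydroxybenzyl)uvarinol, (2S)-5-hydroxy-6,8-bis[2-hydroxy-5-(2-hydroxybenzyl)benzyl]-7-methoxy-2-phenylchroman-4-one | COc1c(Cc2cc(Cc3ccccc3O)ccc2O)c(O)c2c(c1Cc1cc(Cc3ccccc3O)ccc1O)O[C@H](c1ccccc1)CC2=O | target

**Step count**

Total step count: 6. Longest linear sequence: 4 steps (steps 3, 4, 5, 6; the arm branch, steps 1, 2, 5, 6, is equally long).

**Steps most likely to fail**

Step 5. The second benzylation may stall once the flanking methoxy groups are twisted out of conjugation, while the benzylic cation is diverted into alkylating the arm rings (oligomerization) or the benzyl ethers are slowly cleaved by acid. The fallback replaces electrophilic benzylation by cross-coupling. It sets out from 8: the ring closure alone (TFAA, CH2Cl2, 0 °C to rt) is run and 10 is isolated. NBS (2.1 equiv, MeCN, rt) should then brominate the two free ring A carbons to give (2S)-6,8-dibromo-5,7-dimethoxy-2-phenylchroman-4-one F1. Separately, alcohol 4 is converted with PBr3 (CH2Cl2, 0 °C) into 1-(benzyloxy)-4-[2-(benzyloxy)benzyl]-2-(bromomethyl)benzene F2, and this with Zn dust and LiCl (THF, rt) into {2-(benzyloxy)-5-[2-(benzyloxy)benzyl]benzyl}zinc bromide F3. A twofold Negishi coupling of F1 with F3 (Pd(OAc)2, SPhos, THF, 50 °C) comes back to the route at 13.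

Step 6. Selectivity between the two methyl ethers may be lost: the hindered C7 methoxy group, twisted out of the ring plane and close to aryloxyboron groups on the arms, may also be cleaved, or prolonged Lewis acid contact may open ring C and erode C2. The fallback separates the two deprotections. It sets out from 13: MgI2·OEt2 (THF/toluene, 60 °C) should cleave only the C5 methyl ether held in the chelate with C4=O and leave the benzyl ethers, giving (2S)-6,8-bis{2-(benzyloxy)-5-[2-(benzyloxy)benzyl]benzyl}-5-hydroxy-7-methoxy-2-phenylchroman-4-one F4. Hydrogenolysis (H2, Pd/C, EtOAc, rt) then removes the four benzyl ethers and comes back to the route at 14.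

Step 3. The activated β-hydroxy ester may eliminate to ethyl cinnamate, and partial ionization of the benzylic oxyphosphonium ion would erode enantiopurity. The fallback uses an alcohol without acidic α-hydrogens. It sets out from 5: Mitsunobu coupling with commercial (R)-3-chloro-1-phenylpropan-1-ol (ClCC[C@@H](O)c1ccccc1; PPh3, DIAD, THF, 0 °C to rt), a partner of a type widely used for aryl ether formation with clean inversion, should give (S)-1-(3-chloro-1-phenylpropoxy)-3,5-dimethoxybenzene F5. CsOAc (DMF, 80 °C) displaces chloride to give (S)-3-(3,5-dimethoxyphenoxy)-3-phenylpropyl acetate F6. Methanolysis (K2CO3, MeOH, rt) gives (S)-3-(3,5-dimethoxyphenoxy)-3-phenylpropan-1-ol F7. Oxidation with TEMPO (cat.) and PhI(OAc)2 in MeCN/H2O comes back to the route at 8 and also bypasses the saponification of step 4.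

**Further compounds**

F1 | step 5 | (2S)-6,8-dibromo-5,7-dimethoxy-2-phenylchroman-4-one | COc1c(Br)c(OC)c2c(c1Br)O[C@H](c1ccccc1)CC2=O
F2 | step 5 | 1-(benzyloxy)-4-[2-(benzyloxy)benzyl]-2-(bromomethyl)benzene | BrCc1cc(Cc2ccccc2OCc2ccccc2)ccc1OCc1ccccc1
F3 | step 5 | {2-(benzyloxy)-5-[2-(benzyloxy)benzyl]benzyl}zinc bromide | Br[Zn]Cc1cc(Cc2ccccc2OCc2ccccc2)ccc1OCc1ccccc1
F4 | step 6 | (2S)-6,8-bis{2-(benzyloxy)-5-[2-(benzyloxy)benzyl]benzyl}-5-hydroxy-7-methoxy-2-phenylchroman-4-one | COc1c(Cc2cc(Cc3ccccc3OCc3ccccc3)ccc2OCc2ccccc2)c(O)c2c(c1Cc1cc(Cc3ccccc3OCc3ccccc3)ccc1OCc1ccccc1)O[C@H](c1ccccc1)CC2=O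
F5 | step 3 | (S)-1-(3-chloro-1-phenylpropoxy)-3,5-dimethoxybenzene | ClCC[C@H](Oc1cc(OC)cc(OC)c1)c1ccccc1
F6 | step 3 | (S)-3-(3,5-dimethoxyphenoxy)-3-phenylpropyl acetate | CC(=O)OCC[C@H](Oc1cc(OC)cc(OC)c1)c1ccccc1
F7 | step 3 | (S)-3-(3,5-dimethoxyphenoxy)-3-phenylpropan-1-ol | OCC[C@H](Oc1cc(OC)cc(OC)c1)c1ccccc1
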